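The runs were generated by integration from invented constants; scatter was added.

The constant I carried from Tuesday's run was the equal-charge time, 0.898 min: one over the second-order rate constant times [electrophile] at the start, with one nucleophile spent per electrophile. I took it from the last electrophile reading of that run, and as a check it gave 21.8% left at 0.667 min in Saturday's run, where I had read 20.9%.

the same everywhere: electrophile 0.016 M; gas 3.2 mM (held)
- Tuesday's: nucleophile 0.021 M; run made earlier
- Saturday's: nucleophile 0.041 M; run made earlier
- noon: nucleophile 0.0160 M; time 4.0 min
- dusk: nucleophile 0.0240 M; time 4.0 min
- dawn: nucleophile 0.0360 M; time 4.0 min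

- Tuesday's (time / min: electrophile / %, target / %): 0.500: 54.5, 31.8; 1.33: 28.5, 36.3; 2.50: 15.6, 33.2; 4.00: 7.3, 30.8
- Saturday's (time / min: electrophile / %, target / %): 0.333: 41.8, 47.3; 0.667: 20.9, 58.7; 1.50: 3.8, 65.6; 4.00: 0, 65.1

(readings scatter by 0.5 percentage points)

- the analysis behind the earlier runs scatters by 0.5 percentage points, standard deviation
- at the start none of the gas is in solution

- part of the electrophile that has reacted at the end, noon
- part of the electrophile that has reacted at the end, dusk
- part of the electrophile that has reacted at the end, dawn
- what raising the concentration of nucleophile from its lowest to its highest value here does to the part of the electrophile that has reacted (changes below 5 percentage points count as none) (no change / it falls / it rises)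

For the bench, I wrote this down: noon, dusk and dawn start with electrophile, nucleophile and gas and differ in [nucleophile]. With equal charges, the part left is the equal-charge time over itself plus the elapsed time, so I reckoned 81.7% reacted for noon at 4.0 min. The same integrated law with excess nucleophile gave 96.1% for dusk and 99.8% for dawn, a rise of 18 percentage points. I warned against reading reacted electrophile as target: in Tuesday's run target fell from 36.3% at 1.33 min to 30.8% at 4.00 min.

The forecast, slightly above my figure at noon, gave 83%, 96% and 99.9%, and for the trend it rises: “Conversion rises with nucleophile”. The flasks gave 80.5%, 95.7% and 99.8%, and the trend was it rises, by 19 points.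

    electrophile + nucleophile → acid set free + target (k = 1.28 M⁻¹ s⁻¹)
    electrophile + target → side product (k = 0.970 M⁻¹ s⁻¹)
    nucleophile + acid set free ⇌ protonated nucleophile, settled at all times (K = 5.49 × 10⁵ M⁻¹)
    gas ⇌ free base, rate k4*(csat - [free base]) (kL = 0.180 s⁻¹)
    acid set free + free base ⇌ salt of the base (K = 380 M⁻¹, k = 2.87 M⁻¹ s⁻¹)

The difference in [nucleophile] was the main reason for the rise: dawn reached 99.8%, and the same flask with that difference taken away, its nucleophile cut to noon's charge, reached 80.5%. The equal-charge time left 18.3% for noon, and the flask held 20%, beside 17.4% target and 63.1% side product. In a neighbour of noon charged with 0.0096 M of nucleophile, the limiting reagent, the same time gave 55.5% reacted, and that flask stood at 54.9%.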